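**Retrosynthetic overview**
1. The enal is unmasked last, by oxidation of a primary allylic alcohol freed from a 4-methoxybenzyl ether; both tiglates come from one double esterification of the C3 carbinol and the side-chain (R)-carbinol.
2. Feature: in the dihydrofuran ring, C3 is a benzylic carbinol carbon ortho to O1 and C2 is an allylic carbon bonded to O1 and C3; these two carbons are the carbonyl carbon of a salicylaldehyde and the ylidic carbon of a 2-substituted allyl sulfonium salt.
3. Key disconnections: O1–C2 (phenoxide opening of a trans vinyl epoxide with inversion) and C2–C3 (chiral sulfonium ylide addition to the aldehyde), both in one flask as a formal [4+1] annulation.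
4. Ring order: the benzene ring is bought; the oxirane forms and is opened, and the dihydrofuran ring closes, all in step 9.
5. Fragments: the aldehyde comes from 3'-bromo-4'-hydroxyacetophenone (4 steps, side-chain centre by Noyori transfer hydrogenation); the sulfonium salt comes from 2-methylenepropane-1,3-diol and isothiocineole made from (S)-limonene (4 steps).

Key step: step 9

Assumption: the sense of induction is taken from the model in which the alkenyl group of the ylide lies syn to the sulfur lone pair and the aldehyde adds to the ylide face remote from the CMe2 carbon, so that the sulfide from (S)-limonene should give the (S,S)-epoxide; if a model run shows the opposite sense, the sulfide from (R)-limonene is used with nothing else changed.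

**Step 1**
Reactants: 1 3'-bromo-4'-hydroxyacetophenone
Product: 2 1-[3-bromo-4-(triisopropylsilyloxy)phenyl]ethanone
Conditions: i-Pr3SiCl, imidazole, DMF, rt
Reagents that add atoms: chlorotriisopropylsilane, CC(C)[Si](Cl)(C(C)C)C(C)C
Why: Imidazole-mediated silylation of the acidic phenol, the bulky i-Pr3Si ether being chosen because it must later resist an ortho aryllithium and the alkoxide of a betaine.

**Step 2**
Reactants: 2 1-[3-bromo-4-(triisopropylsilyloxy)phenyl]ethanone
Product: 3 (1R)-1-[3-bromo-4-(triisopropylsilyloxy)phenyl]ethanol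
Conditions: RuCl[(R,R)-TsDPEN](p-cymene) (1 mol%), HCO2H/Et3N (5:2), 28 °C
Reagents that add atoms: none
Why: Noyori asymmetric transfer hydrogenation, in which the Ru–H/N–H pair of the (R,R)-TsDPEN complex passes hydride and proton to the aryl methyl ketone through a six-membered outer-sphere transition state in the sense that gives (R)-1-arylethanols, while the formate medium leaves the aryl silyl ether and the aryl bromide alone.

**Step 3**
Reactants: 3 (1R)-1-[3-bromo-4-(triisopropylsilyloxy)phenyl]ethanol
Product: 4 [(1R)-1-[3-bromo-4-(triisopropylsilyloxy)phenyl]ethoxy](tert-butyl)dimethylsilane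
Conditions: TBSCl, imidazole, DMF, rt
Reagents that add atoms: tert-butylchlorodimethylsilane, CC(C)(C)[Si](C)(C)Cl
Why: Standard silylation of a secondary benzylic alcohol, which masks the hydroxyl toward butyllithium and later leaves a benzylic oxygen that is too poor a leaving group to be expelled by a para phenoxide.

**Step 4**
Reactants: 4 [(1R)-1-[3-bromo-4-(triisopropylsilyloxy)phenyl]ethoxy](tert-butyl)dimethylsilane
Product: 6 5-[(1R)-1-(tert-butyldimethylsilyloxy)ethyl]-2-(triisopropylsilyloxy)benzaldehyde, via aryllithium 5 (not isolated)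
Conditions: n-BuLi (1.05 equiv), THF, −78 °C; DMF, −78 to 0 °C; then H2O
Reagents that add atoms: N,N-dimethylformamide, CN(C)C=O; n-butyllithium, [Li]CCCC (supplies the lithium of 5 only)
Why: Bromine–lithium exchange followed by formylation with DMF (Bouveault formylation), where exchange at −78 °C is faster than attack on silicon, the bulky i-Pr3Si group slows the 1,3 O→C silyl shift of the ortho-lithiated aryl silyl ether, and the hemiaminal alkoxide releases the aldehyde only on work-up.

**Step 5**
Reactants: 7 2-methylenepropane-1,3-diol (3 equiv)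
Product: 8 2-[(4-methoxybenzyloxy)methyl]prop-2-en-1-ol
Conditions: NaH (1 equiv), 4-MeOC6H4CH2Cl (1 equiv), Bu4NI (cat.), THF/DMF, 0 °C to rt
Reagents that add atoms: 4-methoxybenzyl chloride, COc1ccc(CCl)cc1
Why: Williamson monoetherification of a symmetrical diol used in excess, the 4-methoxybenzyl ether being chosen instead of a silyl ether so that the primary oxygen stays masked while both silyl groups are removed and can be freed later without acid or base.

**Step 6**
Reactants: 8 2-[(4-methoxybenzyloxy)methyl]prop-2-en-1-ol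
Product: 9 1-({[2-(bromomethyl)prop-2-en-1-yl]oxy}methyl)-4-methoxybenzene
Conditions: CBr4, PPh3, CH2Cl2, 0 °C
Reagents that add atoms: carbon tetrabromide, BrC(Br)(Br)Br
Why: Appel bromination of the primary allylic alcohol through the alkoxyphosphonium bromide under neutral conditions that leave the benzyl ether intact, SN2 and SN2' giving the same bromide because the allyl unit is symmetrical.

**Step 7**
Reactants: 10 (S)-limonene
Product: 11 (1S,4S,5S)-isothiocineole, that is (1S,4S,5S)-4,7,7-trimethyl-6-thiabicyclo[3.2.1]octane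
Conditions: S8, γ-terpinene, neat, 110 °C; distillation
Reagents that add atoms: sulfur (S8), S1SSSSSSS1
Why: Known one-step preparation in which sulfur and the hydrogen donor γ-terpinene add the elements of H2S across both alkenes of limonene through a tertiary thiol and thiyl-radical closure onto the ring alkene, the limonene centre becoming C1, the bridge fixing C5 and hydrogen-atom transfer to the less hindered face of the tertiary radical setting C4.

**Step 8**
Reactants: 9 1-({[2-(bromomethyl)prop-2-en-1-yl]oxy}methyl)-4-methoxybenzene; 11 (1S,4S,5S)-isothiocineole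
Product: 12 (1S,4S,5S)-6-{2-[(4-methoxybenzyloxy)methyl]prop-2-en-1-yl}-4,7,7-trimethyl-6-thiabicyclo[3.2.1]octan-6-ium tetrafluoroborate (allyl group exo on sulfur, on the side of the one-carbon bridge)
Conditions: NaBF4, CH2Cl2/H2O, rt; crystallisation
Reagents that add atoms: sodium tetrafluoroborate, [Na+].F[B-](F)(F)F
Why: SN2 S-alkylation of the sulfide by the allylic bromide on the exo lone pair of sulfur, made irreversible by exchange of bromide for the non-nucleophilic tetrafluoroborate in the two-phase medium, which should give one sulfonium diastereomer.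

**Step 9**
Reactants: 6 5-[(1R)-1-(tert-butyldimethylsilyloxy)ethyl]-2-(triisopropylsilyloxy)benzaldehyde; 12 the sulfonium tetrafluoroborate (1.2 equiv)
Product: 15 (2R,3S)-5-[(1R)-1-(tert-butyldimethylsilyloxy)ethyl]-2-{3-[(4-methoxybenzyl)oxy]prop-1-en-2-yl}-2,3-dihydro-1-benzofuran-3-ol, via trans-vinyl epoxide 13 (not isolated), via epoxy phenoxide 14 (not isolated)
Conditions: P2-Et [EtN=P(NMe2)2N=P(NMe2)3] (1.1 equiv), CH2Cl2, −78 °C; then Bu4NF (1.1 equiv), THF, −78 to 0 °C; then H2O
Reagents that add atoms: tetrabutylammonium fluoride, CCCC[N+](CCCC)(CCCC)CCCC.[F-] (supplies the cation of 14 only)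
Why: The phosphazene base deprotonates the allylic S–CH2 of 12, the ylidic carbon adds to the aldehyde carbon of 6 (C2–C3 bond), and the anti betaine closes by 3-exo-tet displacement of sulfide 11 to the trans (2S,3S)-vinyl epoxide 13, which is the asymmetric sulfonium ylide (Corey–Chaykovsky) epoxidation known for isothiocineole-derived benzyl and allyl salts. One equivalent of Bu4NF then cleaves only the aryl silyl ether, and phenoxide 14 opens the allylic epoxide carbon by SN2 in the 5-endo-tet (epoxide-endo) mode, the only alternative being a four-membered ring, which forms the O1–C2 bond and the dihydrofuran ring as in the known cyclisation of 2-oxiranylphenols to 2,3-dihydrobenzofuran-3-ols. C3 is set by the sulfide, whose ylide holds the alkenyl group syn to the sulfur lone pair and meets the aldehyde on the face remote from the CMe2 carbon, and C2 is set by the anti betaine (trans epoxide) followed by clean inversion, which should give the 2,3-trans ring with 2R,3S. Epoxide closure must outrun the 1,4 O→O shift of silicon to the betaine alkoxide, since a free phenoxide would displace the sulfonium group directly and give the cis isomer, and the bulky i-Pr3Si group together with the non-nucleophilic base at −78 °C secures this. Attack at C2 instead of the terminal CH2 (SN2', a seven-membered closure) or C3 is secured by ring size and allylic activation, and the silanolate at the para benzylic carbon is too poor a leaving group for a para-quinone methide to form, so the (R)-carbinol centre is kept.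

**Step 10**
Reactants: 15 the silyl-protected dihydrobenzofuranol
Product: 16 (2R,3S)-5-[(1R)-1-hydroxyethyl]-2-{3-[(4-methoxybenzyl)oxy]prop-1-en-2-yl}-2,3-dihydro-1-benzofuran-3-ol
Conditions: Bu4NF (2 equiv), THF, rt; then H2O
Reagents that add atoms: none
Why: Fluoride cleavage of the secondary silyl ether (Si–F bond formation) under conditions to which the benzyl ether, the alkene and the two carbinol centres are inert.

**Step 11**
Reactants: 16 the diol; 17 tiglic acid (4 equiv)
Product: 18 (2R,3S)-2-{3-[(4-methoxybenzyl)oxy]prop-1-en-2-yl}-5-[(1R)-1-{[(2E)-2-methylbut-2-enoyl]oxy}ethyl]-2,3-dihydro-1-benzofuran-3-yl (2E)-2-methylbut-2-enoate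
Conditions: DCC (4 equiv), DMAP (0.3 equiv), CH2Cl2, rt
Reagents that add atoms: none
Why: Steglich esterification, in which DCC activates tiglic acid and DMAP relays the acyl group to both secondary benzylic alcohols with retention at carbon, the esters being put on before the enal exists because a 2-(aryloxyalkyl)acrolein would be open to conjugate addition of DMAP and ring opening.

**Step 12**
Reactants: 18 the bis-tiglate 4-methoxybenzyl ether
Product: 19 (2R,3S)-2-(3-hydroxyprop-1-en-2-yl)-5-[(1R)-1-{[(2E)-2-methylbut-2-enoyl]oxy}ethyl]-2,3-dihydro-1-benzofuran-3-yl (2E)-2-methylbut-2-enoate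
Conditions: DDQ (1.3 equiv), CH2Cl2/pH 7 phosphate buffer (10:1), 0 °C to rt
Reagents that add atoms: none
Why: Oxidative cleavage of the 4-methoxybenzyl ether by DDQ (hydride abstraction, oxocarbenium ion, hydrolysis) in buffered wet CH2Cl2, neutral conditions that should spare the two acid-sensitive benzylic esters and the less electron-rich benzofuran arene.

**Step 13**
Reactants: 19 the allylic alcohol
Product: 20 (2R,3S)-2-(3-oxoprop-1-en-2-yl)-5-[(1R)-1-{[(2E)-2-methylbut-2-enoyl]oxy}ethyl]-2,3-dihydro-1-benzofuran-3-yl (2E)-2-methylbut-2-enoate (CNP0292799.1)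
Conditions: TEMPO (0.1 equiv), PhI(OAc)2 (1.2 equiv), CH2Cl2, rt
Reagents that add atoms: none
Why: TEMPO-catalysed oxidation with PhI(OAc)2 as terminal oxidant (oxoammonium ion) converts the only free hydroxyl, a primary allylic one, into the aldehyde without nucleophile or strong acid or base, so neither the esters nor the C2 and C3 centres should be touched.

**Compound list**
1 | 3'-bromo-4'-hydroxyacetophenone | CC(=O)c1ccc(O)c(Br)c1 | starting material
2 | 1-[3-bromo-4-(triisopropylsilyloxy)phenyl]ethanone | CC(=O)c1ccc(O[Si](C(C)C)(C(C)C)C(C)C)c(Br)c1 | intermediate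
3 | (1R)-1-[3-bromo-4-(triisopropylsilyloxy)phenyl]ethanol | C[C@@H](O)c1ccc(O[Si](C(C)C)(C(C)C)C(C)C)c(Br)c1 | intermediate
4 | [(1R)-1-[3-bromo-4-(triisopropylsilyloxy)phenyl]ethoxy](tert-butyl)dimethylsilane | C[C@@H](O[Si](C)(C)C(C)(C)C)c1ccc(O[Si](C(C)C)(C(C)C)C(C)C)c(Br)c1 | intermediate
5 | {5-[(1R)-1-(tert-butyldimethylsilyloxy)ethyl]-2-(triisopropylsilyloxy)phenyl}lithium | C[C@@H](O[Si](C)(C)C(C)(C)C)c1ccc(O[Si](C(C)C)(C(C)C)C(C)C)c([Li])c1 | intermediate (not isolated)
6 | 5-[(1R)-1-(tert-butyldimethylsilyloxy)ethyl]-2-(triisopropylsilyloxy)benzaldehyde | C[C@@H](O[Si](C)(C)C(C)(C)C)c1ccc(O[Si](C(C)C)(C(C)C)C(C)C)c(C=O)c1 | intermediate (key-step precursor)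
7 | 2-methylenepropane-1,3-diol | C=C(CO)CO | starting material
8 | 2-[(4-methoxybenzyloxy)methyl]prop-2-en-1-ol | C=C(CO)COCc1ccc(OC)cc1 | intermediate
9 | 1-({[2-(bromomethyl)prop-2-en-1-yl]oxy}methyl)-4-methoxybenzene | C=C(CBr)COCc1ccc(OC)cc1 | intermediate
10 | (S)-limonene | CC1=CC[C@H](CC1)C(C)=C | starting material
11 | (1S,4S,5S)-isothiocineole | C[C@H]1CC[C@H]2C[C@@H]1SC2(C)C | intermediate
12 | (1S,4S,5S)-6-{2-[(4-methoxybenzyloxy)methyl]prop-2-en-1-yl}-4,7,7-trimethyl-6-thiabicyclo[3.2.1]octan-6-ium tetrafluoroborate | C[C@H]1CC[C@H]2C[C@@H]1[S@+](CC(=C)COCc3ccc(OC)cc3)C2(C)C.F[B-](F)(F)F | intermediate (key-step precursor)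
13 | (2S,3S)-2-{5-[(1R)-1-(tert-butyldimethylsilyloxy)ethyl]-2-(triisopropylsilyloxy)phenyl}-3-{3-[(4-methoxybenzyl)oxy]prop-1-en-2-yl}oxirane | C=C(COCc1ccc(OC)cc1)[C@@H]1O[C@H]1c1cc(ccc1O[Si](C(C)C)(C(C)C)C(C)C)[C@@H](C)O[Si](C)(C)C(C)(C)C | intermediate (not isolated)
14 | tetrabutylammonium 4-[(1R)-1-(tert-butyldimethylsilyloxy)ethyl]-2-[(2S,3S)-3-{3-[(4-methoxybenzyl)oxy]prop-1-en-2-yl}oxiran-2-yl]phenolate | C=C(COCc1ccc(OC)cc1)[C@@H]1O[C@H]1c1cc(ccc1[O-])[C@@H](C)O[Si](C)(C)C(C)(C)C.CCCC[N+](CCCC)(CCCC)CCCC | intermediate (not isolated)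
15 | (2R,3S)-5-[(1R)-1-(tert-butyldimethylsilyloxy)ethyl]-2-{3-[(4-methoxybenzyl)oxy]prop-1-en-2-yl}-2,3-dihydro-1-benzofuran-3-ol | C=C(COCc1ccc(OC)cc1)[C@H]1Oc2ccc([C@@H](C)O[Si](C)(C)C(C)(C)C)cc2[C@@H]1O | intermediate (key-step product)
16 | (2R,3S)-5-[(1R)-1-hydroxyethyl]-2-{3-[(4-methoxybenzyl)oxy]prop-1-en-2-yl}-2,3-dihydro-1-benzofuran-3-ol | C=C(COCc1ccc(OC)cc1)[C@H]1Oc2ccc([C@@H](C)O)cc2[C@@H]1O | intermediate
17 | tiglic acid, (2E)-2-methylbut-2-enoic acid | C/C=C(\C)C(=O)O | starting material
18 | (2R,3S)-2-{3-[(4-methoxybenzyl)oxy]prop-1-en-2-yl}-5-[(1R)-1-{[(2E)-2-methylbut-2-enoyl]oxy}ethyl]-2,3-dihydro-1-benzofuran-3-yl (2E)-2-methylbut-2-enoate | C=C(COCc1ccc(OC)cc1)[C@H]1Oc2ccc([C@@H](C)OC(=O)/C(C)=C/C)cc2[C@@H]1OC(=O)/C(C)=C/C | intermediate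
19 | (2R,3S)-2-(3-hydroxyprop-1-en-2-yl)-5-[(1R)-1-{[(2E)-2-methylbut-2-enoyl]oxy}ethyl]-2,3-dihydro-1-benzofuran-3-yl (2E)-2-methylbut-2-enoate | C=C(CO)[C@H]1Oc2ccc([C@@H](C)OC(=O)/C(C)=C/C)cc2[C@@H]1OC(=O)/C(C)=C/C | intermediate
20 | (2R,3S)-2-(3-oxoprop-1-en-2-yl)-5-[(1R)-1-{[(2E)-2-methylbut-2-enoyl]oxy}ethyl]-2,3-dihydro-1-benzofuran-3-yl (2E)-2-methylbut-2-enoate | C=C(C=O)[C@H]1Oc2ccc([C@@H](C)OC(=O)/C(C)=C/C)cc2[C@@H]1OC(=O)/C(C)=C/C | target

**Step count**
Total: 13 steps. Longest linear sequence: 9 steps (steps 1–4 and 9–13).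

**Steps most likely to fail**

Step 9. What may go wrong: addition of the ylide with low facial or anti selectivity; silyl transfer to the betaine alkoxide before the epoxide closes, which leaks material into the cis series; or opening of the epoxide through an ortho-quinone methide, which would scramble C3. The fallback sets out from aldehyde 6 and bromide 9 and returns to the route at 15 through 13. Bromide 9 is heated with triethyl phosphite (Michaelis–Arbuzov reaction) to give diethyl {2-[(4-methoxybenzyloxy)methyl]prop-2-en-1-yl}phosphonate F1. Its lithium anion (LiN(SiMe3)2, THF, −78 °C to rt) and aldehyde 6 should give, by Horner–Wadsworth–Emmons olefination, tert-butyl{(1R)-1-[3-{(1E)-3-[(4-methoxybenzyloxy)methyl]buta-1,3-dien-1-yl}-4-(triisopropylsilyloxy)phenyl]ethoxy}dimethylsilane F2. Shi epoxidation of its trans-disubstituted styrenyl alkene with the L-fructose-derived ketone catalyst (the enantiomer of the usual D-fructose-derived one), KHSO5 and K2CO3 buffer at pH 10.5 in MeCN/dimethoxymethane/H2O at 0 °C should give epoxide 13 as an isolated compound. Here the reagent fixes the face and the (E)-alkene fixes the trans relationship. Bu4NF then closes the ring to 15 as in step 9.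

Step 4. What may go wrong: migration of the silyl group from oxygen to the lithiated carbon, or protonation or butylation of the aryllithium before it meets DMF. The fallback sets out from bromide 4 and returns at aldehyde 6. Stille coupling of 4 with tributyl(vinyl)stannane (Pd(PPh3)4, toluene, 100 °C) should give tert-butyl{(1R)-1-[3-ethenyl-4-(triisopropylsilyloxy)phenyl]ethoxy}dimethylsilane F3. Lemieux–Johnson cleavage (OsO4 cat., NaIO4, 2,6-lutidine, dioxane/H2O) then gives 6, and no carbanion ortho to the silyl ether is involved.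

Step 11. What may go wrong: slow acylation of the second hydroxyl with build-up of N-acylurea, or loss of the C3 acyloxy group toward the benzofuran when the reaction is forced. The fallback sets out from diol 16 and returns at 18. Both hydroxyls are esterified with 2-(diethoxyphosphoryl)propanoic acid and DCC in CH2Cl2, a fast acylation even for hindered alcohols, to give (2R,3S)-5-[(1R)-1-{[2-(diethoxyphosphoryl)propanoyl]oxy}ethyl]-2-{3-[(4-methoxybenzyl)oxy]prop-1-en-2-yl}-2,3-dihydro-1-benzofuran-3-yl 2-(diethoxyphosphoryl)propanoate F4. A double Horner–Wadsworth–Emmons olefination with acetaldehyde (LiCl, i-Pr2NEt, MeCN) then builds the two (E)-2-methylbut-2-enoates in place and should give 18.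

**Further compounds**
F1 | step 9 | diethyl {2-[(4-methoxybenzyloxy)methyl]prop-2-en-1-yl}phosphonate | C=C(COCc1ccc(OC)cc1)CP(=O)(OCC)OCC
F2 | step 9 | tert-butyl{(1R)-1-[3-{(1E)-3-[(4-methoxybenzyloxy)methyl]buta-1,3-dien-1-yl}-4-(triisopropylsilyloxy)phenyl]ethoxy}dimethylsilane | C=C(COCc1ccc(OC)cc1)/C=C/c1cc(ccc1O[Si](C(C)C)(C(C)C)C(C)C)[C@@H](C)O[Si](C)(C)C(C)(C)C
F3 | step 4 | tert-butyl{(1R)-1-[3-ethenyl-4-(triisopropylsilyloxy)phenyl]ethoxy}dimethylsilane | C=Cc1cc(ccc1O[Si](C(C)C)(C(C)C)C(C)C)[C@@H](C)O[Si](C)(C)C(C)(C)C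
F4 | step 11 | (2R,3S)-5-[(1R)-1-{[2-(diethoxyphosphoryl)propanoyl]oxy}ethyl]-2-{3-[(4-methoxybenzyl)oxy]prop-1-en-2-yl}-2,3-dihydro-1-benzofuran-3-yl 2-(diethoxyphosphoryl)propanoate | C=C(COCc1ccc(OC)cc1)[C@H]1Oc2ccc([C@@H](C)OC(=O)C(C)P(=O)(OCC)OCC)cc2[C@@H]1OC(=O)C(C)P(=O)(OCC)OCC
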